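The isoflavanone is cut across ring C so that ring A comes from an aryne and everything else from a 2-arylacrylic acid. The feature used is the ortho relationship on ring A between C4a, which bears the C4 carbonyl, and C8a, which bears O1. An aryne inserts into the acyl C–O bond of the acid to create exactly this pair (C4–C4a, O1–C8a), and the freed phenoxide closes ring C onto C2 by oxa-Michael addition. The precursors are a symmetric 4,5-dibromoaryne source and a brominated, O-methylated atropic acid; bromine marks C6, C7 and C3′. C7–Br is later turned into OH, the others into prenyl, and C3 is set late by enantioselective protonation.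

Key step: step 6

Remark on the chemistry (assumption): the sense of induction of the binaphthyl acid in step 11 must be confirmed on first use against racemic material; the (S)-catalyst is written, and its mirror image would be used if it leads to the 3S ketone.

Step 1
Reactants: 1 3,4-dibromophenol
Product: 2 4,5-dibromo-2-iodophenol
Conditions: NIS (1.0 equiv), TsOH·H2O (10 mol%), MeCN, 0 °C → rt
Reagents that add atoms: N-iodosuccinimide, O=C1CCC(=O)N1I
Why: Electrophilic aromatic iodination of a phenol; the para position is blocked by bromine and the ortho carbon between OH and Br is crowded, so iodine should enter at the free ortho carbon and supply the one halogen that exchanges faster than bromine in step 2.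

Step 2
Reactants: 2 4,5-dibromo-2-iodophenol
Product: 5 4,5-dibromo-2-(trimethylsilyl)phenyl trifluoromethanesulfonate, via aryl trimethylsilyl ether 3 (not isolated), via lithium silylphenolate 4 (not isolated)
Conditions: HMDS, THF, 70 °C, then evaporation; n-BuLi (1.0 equiv), THF, −100 → −80 °C; Tf2O, −100 °C → rt
Reagents that add atoms: hexamethyldisilazane, C[Si](C)(C)N[Si](C)(C)C; trifluoromethanesulfonic anhydride, O=S(=O)(OS(=O)(=O)C(F)(F)F)C(F)(F)F; n-butyllithium, [Li]CCCC (lithium carried in 4 only)
Why: O-silylation, iodine–lithium exchange (much faster than bromine–lithium exchange at −100 °C), retro-Brook 1,3-shift of silicon from oxygen to the lithiated carbon and O-triflation of the phenolate, the standard entry to ortho-silylaryl triflates.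

Step 3
Reactants: 6 2-(3-bromo-4-methoxyphenyl)acetic acid
Product: 7 methyl 2-(3-bromo-4-methoxyphenyl)acetate
Conditions: MeOH, H2SO4 (cat.), reflux
Reagents that add atoms: methanol, CO
Why: Fischer esterification, needed because the methylenation of step 4 runs through the ester enolate and not the carboxylate.

Step 4
Reactants: 7 methyl 2-(3-bromo-4-methoxyphenyl)acetate
Product: 9 methyl 2-(3-bromo-4-methoxyphenyl)acrylate, via aldol adduct 8 (not isolated)
Conditions: (CH2O)n (2 equiv), K2CO3 (2 equiv), Bu4NI (5 mol%), toluene, 80 °C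
Reagents that add atoms: formaldehyde (as paraformaldehyde), C=O
Why: Aldol addition of the arylacetate enolate to formaldehyde followed by E1cB dehydration (α-methylenation), a routine preparation of 2-arylacrylates.

Step 5
Reactants: 9 methyl 2-(3-bromo-4-methoxyphenyl)acrylate
Product: 10 2-(3-bromo-4-methoxyphenyl)acrylic acid
Conditions: LiOH·H2O (2 equiv), THF/H2O, 0 °C → rt; then 1 M HCl
Reagents that add atoms: lithium hydroxide, [Li+].[OH-]
Why: Saponification of the methyl ester; the low temperature limits conjugate addition of hydroxide to the acrylate.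

Step 6
Reactants: 5 4,5-dibromo-2-(trimethylsilyl)phenyl trifluoromethanesulfonate; 10 2-(3-bromo-4-methoxyphenyl)acrylic acid
Product: 13 rac-6,7-dibromo-3-(3-bromo-4-methoxyphenyl)chroman-4-one, via 4,5-dibromobenzyne 11 (not isolated), via hydroxyaryl enone 12 (not isolated)
Conditions: 5 (1.5 equiv), CsF (4 equiv), THF, 125 °C, sealed tube
Reagents that add atoms: none
Why: Fluoride removes the trimethylsilyl group and triflate leaves, giving the mirror-symmetric aryne 11; the cesium carboxylate of 10 adds through oxygen, the aryl anion attacks its own ester carbonyl and the four-membered alkoxide opens to the ortho-acylphenoxide 12 (net insertion into the acyl C–O bond, forming O1–C8a and C4–C4a). The phenoxide then adds to the unsubstituted terminus of the α-aryl enone, closing ring C in the 6-endo-trig mode (O1–C2), and the enolate is protonated. The closest known reaction type is the fluoride-mediated aryne insertion into carboxylic acids, which with α,β-unsaturated acids continues to chroman-4-ones. C3 arises by uncontrolled protonation and is deliberately left racemic until step 11. Regiochemistry cannot go wrong because both aryne carbons are equivalent (H at C5 and C8, Br at C6 and C7), and bromine in place of prenyl or hydroxyl keeps ene reaction and O-arylation away from the aryne. Acyl transfer should outrun protonation to the simple aryl ester in aprotic THF at high temperature with excess CsF.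

Step 7
Reactants: 13 rac-6,7-dibromo-3-(3-bromo-4-methoxyphenyl)chroman-4-one
Product: 15 rac-6-bromo-3-(3-bromo-4-methoxyphenyl)-7-hydroxychroman-4-one, via C7 pinacol boronate 14 (not isolated)
Conditions: B2pin2 (1.05 equiv), PdCl2(dppf) (3 mol%), KOAc (3 equiv), 1,4-dioxane, 80 °C; Celite filtration; then 30% aq. H2O2 (1.5 equiv), NaHCO3, THF/H2O, 0 °C → rt; Na2S2O3 quench
Reagents that add atoms: bis(pinacolato)diboron, CC1(C)OB(OC1(C)C)B1OC(C)(C)C(C)(C)O1 (boron carried in 14 only); hydrogen peroxide, OO
Why: Miyaura borylation followed by peroxide oxidation of the aryl boronate: zerovalent palladium should insert fastest into C7–Br, the only C–Br bond para to the C4 carbonyl (C6–Br lies para to the donor O1 and the ring B bromide is ortho to a methoxy group), acetate is too weak a base to enolise C3 or open ring C, and hydroperoxide then converts C7–B into C7–OH by 1,2-aryl shift.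

Step 8
Reactants: 15 rac-6-bromo-3-(3-bromo-4-methoxyphenyl)-7-hydroxychroman-4-one
Product: 16 rac-6-bromo-3-(3-bromo-4-hydroxyphenyl)-7-hydroxychroman-4-one
Conditions: BBr3 (3.5 equiv), CH2Cl2, −78 → 0 °C; then aq. NaHCO3
Reagents that add atoms: none
Why: Lewis-acid cleavage of the aryl methyl ether (bromide attacks the methyl group of the boron-complexed ether), placed before any prenyl group exists so that no acid-sensitive alkene is present.

Step 9
Reactants: 16 rac-6-bromo-3-(3-bromo-4-hydroxyphenyl)-7-hydroxychroman-4-one
Product: 17 6-bromo-3-[3-bromo-4-(tert-butyldimethylsilyloxy)phenyl]-4,7-bis(tert-butyldimethylsilyloxy)-2H-chromene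
Conditions: TBSOTf (3.6 equiv), Et3N (6 equiv), CH2Cl2, 0 °C → rt
Reagents that add atoms: tert-butyldimethylsilyl trifluoromethanesulfonate, CC(C)(C)[Si](C)(C)OS(=O)(=O)C(F)(F)F
Why: Silyl triflate/amine silylation caps both phenols and traps the ketone as its only possible enol ether (C3=C4), which removes the acidic C3–H and the base-labile β-aryloxy ketone before the cross-coupling and at the same time provides the substrate of step 11.

Step 10
Reactants: 17 6-bromo-3-[3-bromo-4-(tert-butyldimethylsilyloxy)phenyl]-4,7-bis(tert-butyldimethylsilyloxy)-2H-chromene; 18 prenylboronic acid pinacol ester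
Product: 19 4,7-bis(tert-butyldimethylsilyloxy)-3-[4-(tert-butyldimethylsilyloxy)-3-(3-methylbut-2-enyl)phenyl]-6-(3-methylbut-2-enyl)-2H-chromene
Conditions: 18 (3 equiv), Pd(OAc)2 (5 mol%), t-BuXPhos (10 mol%), K3PO4 (3 M aq., 6 equiv), THF, 40 °C
Reagents that add atoms: none
Why: Suzuki–Miyaura coupling of an allylic boronate at both remaining C–Br bonds; with the bulky di-tert-butylbiarylphosphine the allylpalladium intermediate should settle as the less hindered primary σ-prenyl species before C–C reductive elimination, giving the linear 3-methylbut-2-enyl arene, while the enol ether keeps the ketone out of reach of the aqueous base.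

Step 11
Reactants: 19 4,7-bis(tert-butyldimethylsilyloxy)-3-[4-(tert-butyldimethylsilyloxy)-3-(3-methylbut-2-enyl)phenyl]-6-(3-methylbut-2-enyl)-2H-chromene
Product: 20 (3R)-7-(tert-butyldimethylsilyloxy)-3-[4-(tert-butyldimethylsilyloxy)-3-(3-methylbut-2-enyl)phenyl]-6-(3-methylbut-2-enyl)chroman-4-one
Conditions: (S)-3,3′-bis(2,4,6-triisopropylphenyl)-1,1′-binaphthyl-2,2′-diyl N-triflyl thiophosphoramide (5 mol%), PhOH (1.1 equiv), toluene, 0 °C → rt; filtration through a short silica pad
Reagents that add atoms: none
Why: Catalytic enantioselective protonation of a silyl enol ether by a chiral Brønsted acid: the binaphthyl acid transfers its proton to one face of C3 within a tight ion pair, which sets the C3 stereocentre (R) under catalyst control, and phenol then takes the silyl group from the oxocarbenium ion and regenerates the acid, the enol ether being far more basic than the prenyl alkenes or the aryl silyl ethers.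

Step 12
Reactants: 20 (3R)-7-(tert-butyldimethylsilyloxy)-3-[4-(tert-butyldimethylsilyloxy)-3-(3-methylbut-2-enyl)phenyl]-6-(3-methylbut-2-enyl)chroman-4-one
Product: 21 (3R)-7-hydroxy-3-[4-hydroxy-3-(3-methylbut-2-enyl)phenyl]-6-(3-methylbut-2-enyl)chroman-4-one
Conditions: KHF2 (3 equiv), MeOH, rt
Reagents that add atoms: none
Why: Bifluoride cleavage of the two aryl silyl ethers; the medium is weakly acidic, so C3 should not be enolised (no racemisation) and the ortho-prenyl phenols should not be driven to chromans.

Compound list
1 | 3,4-dibromophenol | Oc1ccc(Br)c(Br)c1 | starting material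
2 | 4,5-dibromo-2-iodophenol | Oc1cc(Br)c(Br)cc1I | intermediate
3 | (4,5-dibromo-2-iodophenoxy)trimethylsilane | C[Si](C)(C)Oc1cc(Br)c(Br)cc1I | intermediate
4 | lithium 4,5-dibromo-2-(trimethylsilyl)phenolate | [Li+].[O-]c1cc(Br)c(Br)cc1[Si](C)(C)C | intermediate
5 | 4,5-dibromo-2-(trimethylsilyl)phenyl trifluoromethanesulfonate | C[Si](C)(C)c1cc(Br)c(Br)cc1OS(=O)(=O)C(F)(F)F | intermediate
6 | 2-(3-bromo-4-methoxyphenyl)acetic acid | COc1ccc(CC(=O)O)cc1Br | starting material
7 | methyl 2-(3-bromo-4-methoxyphenyl)acetate | COC(=O)Cc1ccc(OC)c(Br)c1 | intermediate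
8 | methyl 2-(3-bromo-4-methoxyphenyl)-3-hydroxypropanoate (racemic) | COC(=O)C(CO)c1ccc(OC)c(Br)c1 | intermediate
9 | methyl 2-(3-bromo-4-methoxyphenyl)acrylate | C=C(C(=O)OC)c1ccc(OC)c(Br)c1 | intermediate
10 | 2-(3-bromo-4-methoxyphenyl)acrylic acid | C=C(C(=O)O)c1ccc(OC)c(Br)c1 | intermediate
11 | 4,5-dibromobenzyne | BrC1=CC#CC=C1Br | intermediate
12 | 1-(4,5-dibromo-2-hydroxyphenyl)-2-(3-bromo-4-methoxyphenyl)prop-2-en-1-one (present as its cesium phenoxide) | C=C(C(=O)c1cc(Br)c(Br)cc1O)c1ccc(OC)c(Br)c1 | intermediate
13 | rac-6,7-dibromo-3-(3-bromo-4-methoxyphenyl)chroman-4-one | O=C1c2cc(Br)c(Br)cc2OCC1c1ccc(OC)c(Br)c1 | intermediate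
14 | rac-6-bromo-3-(3-bromo-4-methoxyphenyl)-7-(4,4,5,5-tetramethyl-1,3,2-dioxaborolan-2-yl)chroman-4-one | COc1ccc(C2COc3cc(B4OC(C)(C)C(C)(C)O4)c(Br)cc3C2=O)cc1Br | intermediate
15 | rac-6-bromo-3-(3-bromo-4-methoxyphenyl)-7-hydroxychroman-4-one | COc1ccc(C2COc3cc(O)c(Br)cc3C2=O)cc1Br | intermediate
16 | rac-6-bromo-3-(3-bromo-4-hydroxyphenyl)-7-hydroxychroman-4-one | Oc1ccc(C2COc3cc(O)c(Br)cc3C2=O)cc1Br | intermediate
17 | 6-bromo-3-[3-bromo-4-(tert-butyldimethylsilyloxy)phenyl]-4,7-bis(tert-butyldimethylsilyloxy)-2H-chromene | CC(C)(C)[Si](C)(C)Oc1ccc(C2=C(O[Si](C)(C)C(C)(C)C)c3cc(Br)c(O[Si](C)(C)C(C)(C)C)cc3OC2)cc1Br | intermediate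
18 | prenylboronic acid pinacol ester | CC(C)=CCB1OC(C)(C)C(C)(C)O1 | starting material
19 | 4,7-bis(tert-butyldimethylsilyloxy)-3-[4-(tert-butyldimethylsilyloxy)-3-(3-methylbut-2-enyl)phenyl]-6-(3-methylbut-2-enyl)-2H-chromene | CC(C)=CCc1cc(C2=C(O[Si](C)(C)C(C)(C)C)c3cc(CC=C(C)C)c(O[Si](C)(C)C(C)(C)C)cc3OC2)ccc1O[Si](C)(C)C(C)(C)C | intermediate
20 | (3R)-7-(tert-butyldimethylsilyloxy)-3-[4-(tert-butyldimethylsilyloxy)-3-(3-methylbut-2-enyl)phenyl]-6-(3-methylbut-2-enyl)chroman-4-one | CC(C)=CCc1cc([C@@H]2COc3cc(O[Si](C)(C)C(C)(C)C)c(CC=C(C)C)cc3C2=O)ccc1O[Si](C)(C)C(C)(C)C | intermediate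
21 | (3R)-7-hydroxy-3-[4-hydroxy-3-(3-methylbut-2-enyl)phenyl]-6-(3-methylbut-2-enyl)chroman-4-one | CC(C)=CCc1cc([C@@H]2COc3cc(O)c(CC=C(C)C)cc3C2=O)ccc1O | target

Total step count: 12. Longest linear sequence: 10 steps (6 to 21 through steps 3–12); the aryne branch (steps 1–2) joins at step 6.

Steps most likely to fail

Step 6. The aryl anion may be protonated before acyl transfer (giving only the aryl ester), the acrylate may polymerise or react with the aryne through its alkene, and the product enolate may be arylated by excess aryne. The fallback leaves aryne chemistry and builds the same ring from a deoxybenzoin. It sets out from 1 and 6: Steglich esterification (DCC, DMAP, CH2Cl2) should give 3,4-dibromophenyl 2-(3-bromo-4-methoxyphenyl)acetate F1. Fries rearrangement (AlCl3, chlorobenzene, 110 °C) should move the acyl group to the free, less hindered ortho carbon and give 1-(4,5-dibromo-2-hydroxyphenyl)-2-(3-bromo-4-methoxyphenyl)ethan-1-one F2. Mannich methylenation with paraformaldehyde and Et2NH in refluxing EtOH then generates enone 12 in the flask, and its oxa-Michael closure returns the route to 13.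

Step 11. Facial discrimination may be poor with the bulky silyl group on a chromene enol ether, the acid may slowly racemise the product after turnover, or it may trigger cyclisation of a prenyl group. The fallback is a dynamic kinetic resolution by reduction. It sets out from 19: brief hydrolysis of the enol ether (0.5 M HCl, THF, 0 °C) should give racemic 7-(tert-butyldimethylsilyloxy)-3-[4-(tert-butyldimethylsilyloxy)-3-(3-methylbut-2-enyl)phenyl]-6-(3-methylbut-2-enyl)chroman-4-one F4. Noyori-type transfer hydrogenation with RuCl(p-cymene)[(R,R)-TsDPEN] in HCO2H/Et3N should then act while C3 epimerises through the enol, hydride arriving anti to the C3 aryl group, to give the cis alcohol (3R,4R)-7-(tert-butyldimethylsilyloxy)-3-[4-(tert-butyldimethylsilyloxy)-3-(3-methylbut-2-enyl)phenyl]-6-(3-methylbut-2-enyl)chroman-4-ol F5. The catalyst antipode is chosen by analogy with simple aryl ketones, where the (R,R)-complex gives the R carbinol. Dess–Martin oxidation buffered with NaHCO3 (CH2Cl2, 0 °C) should restore the ketone without touching C3 and rejoin the route at 20.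

Step 7. Palladium may not distinguish C7–Br from C6–Br well enough, or may borylate twice. The fallback lets the carbonyl choose the site by addition–elimination instead. It sets out from 13: NaOMe (1.2 equiv) in DMSO at 50 °C should displace only the bromide para to C4 and give rac-6-bromo-3-(3-bromo-4-methoxyphenyl)-7-methoxychroman-4-one F3. This substitution is inherently site-specific but was not made the main route because C3 enolisation in base slows it and endangers ring C. BBr3 (CH2Cl2, −78 °C → rt) then cleaves both methyl ethers and the route is rejoined at 16, bypassing 15.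

Further compounds
F1 | step 6 | 3,4-dibromophenyl 2-(3-bromo-4-methoxyphenyl)acetate | COc1ccc(CC(=O)Oc2ccc(Br)c(Br)c2)cc1Br
F2 | step 6 | 1-(4,5-dibromo-2-hydroxyphenyl)-2-(3-bromo-4-methoxyphenyl)ethan-1-one | O=C(Cc1ccc(OC)c(Br)c1)c1cc(Br)c(Br)cc1O
F3 | step 7 | rac-6-bromo-3-(3-bromo-4-methoxyphenyl)-7-methoxychroman-4-one | COc1cc2OCC(c3ccc(OC)c(Br)c3)C(=O)c2cc1Br
F4 | step 11 | rac-7-(tert-butyldimethylsilyloxy)-3-[4-(tert-butyldimethylsilyloxy)-3-(3-methylbut-2-enyl)phenyl]-6-(3-methylbut-2-enyl)chroman-4-one | CC(C)=CCc1cc(C2COc3cc(O[Si](C)(C)C(C)(C)C)c(CC=C(C)C)cc3C2=O)ccc1O[Si](C)(C)C(C)(C)C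
F5 | step 11 | (3R,4R)-7-(tert-butyldimethylsilyloxy)-3-[4-(tert-butyldimethylsilyloxy)-3-(3-methylbut-2-enyl)phenyl]-6-(3-methylbut-2-enyl)chroman-4-ol | CC(C)=CCc1cc([C@@H]2COc3cc(O[Si](C)(C)C(C)(C)C)c(CC=C(C)C)cc3[C@@H]2O)ccc1O[Si](C)(C)C(C)(C)C
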